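**Strategy.** Ring A, the central benzene (C1 carries the quinone methide carbon C-alpha, C2 the 4-hydroxyphenyl group, C3 and C4 hydrogen, C5 CH2OH, C6 the arylethynyl group), is cut into three alkynes. The C5 CH2OH and the inner alkyne carbon on C6 are read as a ring-opened phthalide, so an ester tether joins the C4–C5 alkyne to the C6–C1 alkyne, which already carries C-alpha as a diaryl carbinol methyl ether. One [Rh(cod)2]BF4/BINAP-catalysed (2+2+2) cycloaddition of this propargyl alkynoate with an aryl(trimethylsilyl)alkyne forms C5–C6, C1–C2 and C3–C4, so that ring A and the lactone ring arise in the same operation. The silyl group directs the aryl group to C2 and is then removed.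

Key step: step 7

Remark on the chemistry: selaginellin has no stereocentre; lactol 16 is a racemate whose hemiacetal centre disappears in step 10, and the deprotected triaryl carbinol ether is assumed to settle as the quinone methide once the acid is neutralised.

**Step 1**
Reactants: 1 4,4'-dihydroxybenzophenone
Product: 2 bis[4-(methoxymethoxy)phenyl]methanone
Conditions: MOMCl, i-Pr2NEt, DMF, 0 °C to rt
Reagents that add atoms: chloromethyl methyl ether, COCCl
Why: Base-mediated O-alkylation of both phenols (Williamson-type acetal formation) should give ethers that withstand the Grignard, alkyllithium, hydride and Pd(PPh3)2Cl2/CuI steps and are released by acid only at the end.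

**Step 2**
Reactants: 2 bis[4-(methoxymethoxy)phenyl]methanone; 3 ethynylmagnesium bromide
Product: 4 1,1-bis[4-(methoxymethoxy)phenyl]prop-2-yn-1-ol
Conditions: THF, 0 °C to 40 °C; aq NH4Cl
Reagents that add atoms: none
Why: 1,2-Addition of an alkynyl Grignard reagent to a diaryl ketone is a standard route to 1,1-diarylpropargyl alcohols and creates no stereocentre because both aryl groups are identical.

**Step 3**
Reactants: 4 1,1-bis[4-(methoxymethoxy)phenyl]prop-2-yn-1-ol
Product: 6 3-methoxy-3,3-bis[4-(methoxymethoxy)phenyl]prop-1-yne, via sodium alkoxide 5 (not isolated)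
Conditions: NaH, THF/DMF, 0 °C; then MeI, 0 °C to rt
Reagents that add atoms: iodomethane, CI
Why: Williamson etherification of the tertiary alkoxide should be clean because NaH deprotonates the alcohol far faster than the alkyne C–H, and the methyl ether later keeps the carbinol oxygen from attacking the lactone carbonyl on C6.

**Step 4**
Reactants: 6 3-methoxy-3,3-bis[4-(methoxymethoxy)phenyl]prop-1-yne; 7 propargyl chloroformate
Product: 9 prop-2-yn-1-yl 4-methoxy-4,4-bis[4-(methoxymethoxy)phenyl]but-2-ynoate, via lithium acetylide 8 (not isolated)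
Conditions: n-BuLi, THF, −78 °C; then cannulated into 7 (1.5 equiv), THF, −78 °C
Reagents that add atoms: none
Why: C-Acylation of a lithium acetylide with a chloroformate is the usual alkynoate synthesis, and inverse addition at −78 °C should let acylation outrun proton transfer from the propargyl C–H and conjugate addition to the product.

**Step 5**
Reactants: 10 4-iodophenol
Product: 11 1-iodo-4-(methoxymethoxy)benzene
Conditions: MOMCl, i-Pr2NEt, CH2Cl2, 0 °C to rt
Reagents that add atoms: chloromethyl methyl ether, COCCl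
Why: The same Williamson-type acetal protection as in step 1 gives one aryl iodide that serves both the silyl alkyne (step 6) and the late arylation (step 11).

**Step 6**
Reactants: 11 1-iodo-4-(methoxymethoxy)benzene; 12 ethynyltrimethylsilane
Product: 13 trimethyl{[4-(methoxymethoxy)phenyl]ethynyl}silane
Conditions: Pd(PPh3)2Cl2, CuI, Et3N, THF, rt
Reagents that add atoms: none
Why: Sonogashira coupling of an aryl iodide with a terminal silyl alkyne proceeds at room temperature and leaves the C–Si bond and the acetal untouched.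

**Step 7**
Reactants: 9 prop-2-yn-1-yl 4-methoxy-4,4-bis[4-(methoxymethoxy)phenyl]but-2-ynoate; 13 trimethyl{[4-(methoxymethoxy)phenyl]ethynyl}silane
Product: 14 7-{methoxybis[4-(methoxymethoxy)phenyl]methyl}-6-[4-(methoxymethoxy)phenyl]-5-(trimethylsilyl)isobenzofuran-1(3H)-one
Conditions: [Rh(cod)2]BF4 (10 mol %), rac-BINAP (10 mol %), pre-treated with H2; ClCH2CH2Cl, 60 °C; 9 added by syringe pump to 13 (3 equiv)
Reagents that add atoms: none
Why: Oxidative cyclisation of the two tethered alkynes of 9 on cationic monovalent rhodium forms C5–C6 and gives a bicyclic rhodacyclopentadiene with the metal on C4 (H) and C1 (carbinol ether); alkyne 13 then inserts and reductive elimination forms C3–C4 and C1–C2. The closest known reaction type is the [Rh(cod)2]BF4/BINAP-catalysed (2+2+2) cycloaddition of ester-tethered 1,6-diynes with monoalkynes to phthalides, here stretched to a more crowded C1–C2–C3 edge. The five-membered lactone closes by exo oxidative coupling of the 1,6-diyne, fused at C5–C6, and ring A closes by insertion and reductive elimination around the metallacycle. No stereocentre is formed. The step needs one orientation of 13: the spherical SiMe3 group cannot sit beside the quaternary substituent on C1, so it should take C3 next to C4–H, while the flat aryl ring, which can twist out of plane, takes C2. Slow addition of 9 to an excess of 13 should suppress self-trimerisation of the diyne through its free terminal alkyne.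

**Step 8**
Reactants: 14 7-{methoxybis[4-(methoxymethoxy)phenyl]methyl}-6-[4-(methoxymethoxy)phenyl]-5-(trimethylsilyl)isobenzofuran-1(3H)-one
Product: 15 7-{methoxybis[4-(methoxymethoxy)phenyl]methyl}-6-[4-(methoxymethoxy)phenyl]isobenzofuran-1(3H)-one
Conditions: Bu4NF·3H2O, DMF, 80 °C; pH 7 phosphate buffer
Reagents that add atoms: none
Why: Fluoride-induced protodesilylation of the aryl silane should be favoured because the silyl group stands para to the lactone carbonyl and is pressed against the C2 aryl ring, and it is placed here so that no fluoride or base ever meets an ortho-alkynyl benzyl alcohol.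

**Step 9**
Reactants: 15 7-{methoxybis[4-(methoxymethoxy)phenyl]methyl}-6-[4-(methoxymethoxy)phenyl]isobenzofuran-1(3H)-one
Product: 16 7-{methoxybis[4-(methoxymethoxy)phenyl]methyl}-6-[4-(methoxymethoxy)phenyl]-1,3-dihydroisobenzofuran-1-ol (racemic)
Conditions: i-Bu2AlH, CH2Cl2, −78 °C; aq potassium sodium tartrate
Reagents that add atoms: none
Why: Partial reduction of a lactone with i-Bu2AlH stops at the lactol because the aluminium acetal is stable at −78 °C, and the new hemiacetal centre is formed as a racemate that is erased in step 10.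

**Step 10**
Reactants: 16 7-{methoxybis[4-(methoxymethoxy)phenyl]methyl}-6-[4-(methoxymethoxy)phenyl]-1,3-dihydroisobenzofuran-1-ol
Product: 18 {3-ethynyl-4'-(methoxymethoxy)-2-{methoxybis[4-(methoxymethoxy)phenyl]methyl}biphenyl-4-yl}methanol, via ring-opened hydroxy aldehyde 17 (not isolated)
Conditions: dimethyl (1-diazo-2-oxopropyl)phosphonate, K2CO3, MeOH/THF, 0 °C to rt
Reagents that add atoms: dimethyl (1-diazo-2-oxopropyl)phosphonate, CC(=O)C(=[N+]=[N-])P(=O)(OC)OC
Why: In the Ohira–Bestmann (Seyferth–Gilbert) homologation the lactol reacts through its hydroxy aldehyde tautomer with the diazophosphonate anion made in the flask, and loss of dimethyl phosphate and N2 followed by a 1,2-hydrogen shift of the alkylidene carbene gives the terminal alkyne on C6 and leaves the C5 CH2OH free.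

**Step 11**
Reactants: 18 {3-ethynyl-4'-(methoxymethoxy)-2-{methoxybis[4-(methoxymethoxy)phenyl]methyl}biphenyl-4-yl}methanol; 11 1-iodo-4-(methoxymethoxy)benzene
Product: 19 {4'-(methoxymethoxy)-2-{methoxybis[4-(methoxymethoxy)phenyl]methyl}-3-{[4-(methoxymethoxy)phenyl]ethynyl}biphenyl-4-yl}methanol
Conditions: Pd(PPh3)2Cl2, CuI, Et3N, THF, rt, degassed
Reagents that add atoms: none
Why: Sonogashira coupling occurs at the remote end of the linear alkyne, so the crowding around C6 matters little, and the free benzylic alcohol and the acetals tolerate Et3N at room temperature.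

**Step 12**
Reactants: 19 {4'-(methoxymethoxy)-2-{methoxybis[4-(methoxymethoxy)phenyl]methyl}-3-{[4-(methoxymethoxy)phenyl]ethynyl}biphenyl-4-yl}methanol
Product: 21 selaginellin, via triarylmethylium chloride 20 (not isolated)
Conditions: 3 M aq HCl, THF, 45 °C; then aq NaHCO3
Reagents that add atoms: none
Why: Aqueous acid should hydrolyse the four methoxymethyl acetals and ionise the doubly para-oxygenated triarylmethyl ether (SN1) to a carbenium ion that loses a phenolic proton on neutralisation to give the quinone methide, with no stereocentre involved.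

**Compound list**

1 | 4,4'-dihydroxybenzophenone | O=C(c1ccc(O)cc1)c1ccc(O)cc1 | starting material
2 | bis[4-(methoxymethoxy)phenyl]methanone | O=C(c1ccc(OCOC)cc1)c1ccc(OCOC)cc1 | intermediate
3 | ethynylmagnesium bromide | C#C[Mg]Br | starting material
4 | 1,1-bis[4-(methoxymethoxy)phenyl]prop-2-yn-1-ol | C#CC(O)(c1ccc(OCOC)cc1)c1ccc(OCOC)cc1 | intermediate
5 | sodium 1,1-bis[4-(methoxymethoxy)phenyl]prop-2-yn-1-olate | C#CC([O-])(c1ccc(OCOC)cc1)c1ccc(OCOC)cc1.[Na+] | intermediate
6 | 3-methoxy-3,3-bis[4-(methoxymethoxy)phenyl]prop-1-yne | C#CC(OC)(c1ccc(OCOC)cc1)c1ccc(OCOC)cc1 | intermediate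
7 | propargyl chloroformate (prop-2-yn-1-yl carbonochloridate) | C#CCOC(=O)Cl | starting material
8 | {3-methoxy-3,3-bis[4-(methoxymethoxy)phenyl]prop-1-yn-1-yl}lithium | [Li]C#CC(OC)(c1ccc(OCOC)cc1)c1ccc(OCOC)cc1 | intermediate
9 | prop-2-yn-1-yl 4-methoxy-4,4-bis[4-(methoxymethoxy)phenyl]but-2-ynoate | C#CCOC(=O)C#CC(OC)(c1ccc(OCOC)cc1)c1ccc(OCOC)cc1 | intermediate
10 | 4-iodophenol | Oc1ccc(I)cc1 | starting material
11 | 1-iodo-4-(methoxymethoxy)benzene | COCOc1ccc(I)cc1 | intermediate
12 | ethynyltrimethylsilane | C#C[Si](C)(C)C | starting material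
13 | trimethyl{[4-(methoxymethoxy)phenyl]ethynyl}silane | C[Si](C)(C)C#Cc1ccc(OCOC)cc1 | intermediate
14 | 7-{methoxybis[4-(methoxymethoxy)phenyl]methyl}-6-[4-(methoxymethoxy)phenyl]-5-(trimethylsilyl)isobenzofuran-1(3H)-one | O=C1OCc2cc([Si](C)(C)C)c(-c3ccc(OCOC)cc3)c(C(OC)(c3ccc(OCOC)cc3)c3ccc(OCOC)cc3)c21 | intermediate
15 | 7-{methoxybis[4-(methoxymethoxy)phenyl]methyl}-6-[4-(methoxymethoxy)phenyl]isobenzofuran-1(3H)-one | O=C1OCc2ccc(-c3ccc(OCOC)cc3)c(C(OC)(c3ccc(OCOC)cc3)c3ccc(OCOC)cc3)c21 | intermediate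
16 | 7-{methoxybis[4-(methoxymethoxy)phenyl]methyl}-6-[4-(methoxymethoxy)phenyl]-1,3-dihydroisobenzofuran-1-ol (racemic) | OC1OCc2ccc(-c3ccc(OCOC)cc3)c(C(OC)(c3ccc(OCOC)cc3)c3ccc(OCOC)cc3)c21 | intermediate
17 | 6-(hydroxymethyl)-2-{methoxybis[4-(methoxymethoxy)phenyl]methyl}-3-[4-(methoxymethoxy)phenyl]benzaldehyde | O=Cc1c(CO)ccc(-c2ccc(OCOC)cc2)c1C(OC)(c1ccc(OCOC)cc1)c1ccc(OCOC)cc1 | intermediate
18 | {3-ethynyl-4'-(methoxymethoxy)-2-{methoxybis[4-(methoxymethoxy)phenyl]methyl}biphenyl-4-yl}methanol | C#Cc1c(CO)ccc(-c2ccc(OCOC)cc2)c1C(OC)(c1ccc(OCOC)cc1)c1ccc(OCOC)cc1 | intermediate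
19 | {4'-(methoxymethoxy)-2-{methoxybis[4-(methoxymethoxy)phenyl]methyl}-3-{[4-(methoxymethoxy)phenyl]ethynyl}biphenyl-4-yl}methanol | OCc1ccc(-c2ccc(OCOC)cc2)c(C(OC)(c2ccc(OCOC)cc2)c2ccc(OCOC)cc2)c1C#Cc1ccc(OCOC)cc1 | intermediate
20 | {4'-hydroxy-4-(hydroxymethyl)-3-[(4-hydroxyphenyl)ethynyl]biphenyl-2-yl}bis(4-hydroxyphenyl)methylium chloride | OCc1ccc(-c2ccc(O)cc2)c([C+](c2ccc(O)cc2)c2ccc(O)cc2)c1C#Cc1ccc(O)cc1.[Cl-] | intermediate
21 | selaginellin | O=C1C=CC(=C(c2ccc(O)cc2)c2c(-c3ccc(O)cc3)ccc(CO)c2C#Cc2ccc(O)cc2)C=C1 | target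

**Totals.** Total step count: 12. Longest linear sequence: 10 steps (steps 1 to 4 and 7 to 12, from 1 to 21).

**Steps most likely to fail**

Step 7. Insertion of the third alkyne next to the quaternary substituent on C1 may be too slow, so that the diyne is consumed by self-oligomerisation through its terminal alkyne. The fallback builds the same phthalide by an intramolecular Diels–Alder reaction without metal or silicon; it sets out from 6 and comes back at 15, so steps 7 and 8 are both skipped.
- Alkyne 6 is deprotonated with n-BuLi and carboxylated with CO2 to 4-methoxy-4,4-bis[4-(methoxymethoxy)phenyl]but-2-ynoic acid F1.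
- In parallel, 4-hydroxybenzaldehyde is protected with MOMCl and i-Pr2NEt to 4-(methoxymethoxy)benzaldehyde F2.
- Horner–Wadsworth–Emmons olefination of F2 with triethyl 4-phosphonocrotonate (LiN(SiMe3)2, THF) should give ethyl (2E,4E)-5-[4-(methoxymethoxy)phenyl]penta-2,4-dienoate F3.
- Reduction with i-Bu2AlH should give (2E,4E)-5-[4-(methoxymethoxy)phenyl]penta-2,4-dien-1-ol F4.
- Esterification of F1 with F4 (DCC, DMAP, CH2Cl2, 0 °C) gives (2E,4E)-5-[4-(methoxymethoxy)phenyl]penta-2,4-dien-1-yl 4-methoxy-4,4-bis[4-(methoxymethoxy)phenyl]but-2-ynoate F5.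
- Heating (o-dichlorobenzene, about 160 °C) should bring about the intramolecular Diels–Alder reaction of diene and alkynoate to the cis-3a,6-dihydroisobenzofuranone F6. The diene carbons become C5, C4, C3 and C2, and the ester tether fixes the aryl group at C2.
- DDQ then aromatises ring A to 15.

Step 8. Carbon–silicon cleavage may stay incomplete, or hydroxide formed from wet fluoride may open the lactone and let the carboxylate capture an ionised C-alpha. The fallback carries the silyl group to the end and removes it by acid; it sets out from 14 and comes back at 21.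
- Reduction of 14 with i-Bu2AlH at −78 °C gives the silylated lactol F7.
- Ohira–Bestmann homologation gives the silylated ethynylbenzyl alcohol F8.
- Sonogashira coupling with 11 (Pd(PPh3)2Cl2, CuI, Et3N) gives the silylated diaryl alkyne F9.
- CF3CO2H in wet CH2Cl2 should then effect ipso-protodesilylation at C3 together with acetal cleavage and ionisation of the methyl ether, and neutralisation gives 21.

Step 10. The ring–chain equilibrium may lie on the lactol side, and addition to the hindered aldehyde may be slow, so that the diazophosphonate decays before it reacts. The fallback uses an open-chain aldehyde that cannot close; it sets out from 15 and comes back at 18.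
- LiAlH4 (THF, 0 °C) reduces 15 to the biphenyl-3,4-diyldimethanol F10.
- TBSCl and imidazole silylate the less hindered C5 CH2OH to give the mono-silyl ether F11.
- Dess–Martin periodinane oxidises the remaining C6 CH2OH to the silyloxy aldehyde F12.
- Lithiated trimethylsilyldiazomethane (Me3SiCHN2, n-BuLi, THF, −78 °C to rt; Colvin rearrangement), a small and strongly nucleophilic reagent, should convert F12 into the ethynyl silyl ether F13.
- Bu4NF with acetic acid at 0 °C frees the alcohol and gives 18.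

**Further compounds**

F1 | step 7 | 4-methoxy-4,4-bis[4-(methoxymethoxy)phenyl]but-2-ynoic acid | OC(=O)C#CC(OC)(c1ccc(OCOC)cc1)c1ccc(OCOC)cc1
F2 | step 7 | 4-(methoxymethoxy)benzaldehyde | O=Cc1ccc(OCOC)cc1
F3 | step 7 | ethyl (2E,4E)-5-[4-(methoxymethoxy)phenyl]penta-2,4-dienoate | CCOC(=O)/C=C/C=C/c1ccc(OCOC)cc1
F4 | step 7 | (2E,4E)-5-[4-(methoxymethoxy)phenyl]penta-2,4-dien-1-ol | OC/C=C/C=C/c1ccc(OCOC)cc1
F5 | step 7 | (2E,4E)-5-[4-(methoxymethoxy)phenyl]penta-2,4-dien-1-yl 4-methoxy-4,4-bis[4-(methoxymethoxy)phenyl]but-2-ynoate | COCOc1ccc(/C=C/C=C/COC(=O)C#CC(OC)(c2ccc(OCOC)cc2)c2ccc(OCOC)cc2)cc1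
F6 | step 7 | cis-7-{methoxybis[4-(methoxymethoxy)phenyl]methyl}-6-[4-(methoxymethoxy)phenyl]-3a,6-dihydroisobenzofuran-1(3H)-one (racemic, 3a-H and 6-H cis) | O=C1OC[C@@H]2C=C[C@H](c3ccc(OCOC)cc3)C(C(OC)(c3ccc(OCOC)cc3)c3ccc(OCOC)cc3)=C12
F7 | step 8 | 7-{methoxybis[4-(methoxymethoxy)phenyl]methyl}-6-[4-(methoxymethoxy)phenyl]-5-(trimethylsilyl)-1,3-dihydroisobenzofuran-1-ol (racemic) | OC1OCc2cc([Si](C)(C)C)c(-c3ccc(OCOC)cc3)c(C(OC)(c3ccc(OCOC)cc3)c3ccc(OCOC)cc3)c21
F8 | step 8 | {3-ethynyl-4'-(methoxymethoxy)-2-{methoxybis[4-(methoxymethoxy)phenyl]methyl}-6-(trimethylsilyl)biphenyl-4-yl}methanol | C#Cc1c(CO)cc([Si](C)(C)C)c(-c2ccc(OCOC)cc2)c1C(OC)(c1ccc(OCOC)cc1)c1ccc(OCOC)cc1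
F9 | step 8 | {4'-(methoxymethoxy)-2-{methoxybis[4-(methoxymethoxy)phenyl]methyl}-3-{[4-(methoxymethoxy)phenyl]ethynyl}-6-(trimethylsilyl)biphenyl-4-yl}methanol | OCc1cc([Si](C)(C)C)c(-c2ccc(OCOC)cc2)c(C(OC)(c2ccc(OCOC)cc2)c2ccc(OCOC)cc2)c1C#Cc1ccc(OCOC)cc1
F10 | step 10 | {4'-(methoxymethoxy)-2-{methoxybis[4-(methoxymethoxy)phenyl]methyl}biphenyl-3,4-diyl}dimethanol | OCc1ccc(-c2ccc(OCOC)cc2)c(C(OC)(c2ccc(OCOC)cc2)c2ccc(OCOC)cc2)c1CO
F11 | step 10 | {4-[(tert-butyldimethylsilyloxy)methyl]-4'-(methoxymethoxy)-2-{methoxybis[4-(methoxymethoxy)phenyl]methyl}biphenyl-3-yl}methanol | CC(C)(C)[Si](C)(C)OCc1ccc(-c2ccc(OCOC)cc2)c(C(OC)(c2ccc(OCOC)cc2)c2ccc(OCOC)cc2)c1CO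
F12 | step 10 | 4-[(tert-butyldimethylsilyloxy)methyl]-4'-(methoxymethoxy)-2-{methoxybis[4-(methoxymethoxy)phenyl]methyl}biphenyl-3-carbaldehyde | CC(C)(C)[Si](C)(C)OCc1ccc(-c2ccc(OCOC)cc2)c(C(OC)(c2ccc(OCOC)cc2)c2ccc(OCOC)cc2)c1C=O
F13 | step 10 | tert-butyl{[3-ethynyl-4'-(methoxymethoxy)-2-{methoxybis[4-(methoxymethoxy)phenyl]methyl}biphenyl-4-yl]methoxy}dimethylsilane | CC(C)(C)[Si](C)(C)OCc1ccc(-c2ccc(OCOC)cc2)c(C(OC)(c2ccc(OCOC)cc2)c2ccc(OCOC)cc2)c1C#C
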